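## Retrosynthetic overview
1. Dienone ring (formed last): selaginellin ⇒ its hydrate, the tetraphenolic triaryl carbinol. Loss of water with dearomatisation of one p-hydroxyphenyl ring is the presumed closing event of the biogenesis.
2. Carbinol ⇒ ring-B carboxylate + two p-oxygenated aryl anions, which stand in for the two phenol units captured by the acid-level carbon.
3. Ring B (central benzene, the only ring built de novo, formed first) ⇒ head-to-tail [4+2] union and aromatisation of two p-coumarate-type C6–C5 chains: an alcohol-level (E,E)-arylpentadienol (4π) and an acid-level arylpentadiynoate (2π). The unused triple bond survives as the arylethynyl arm.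
4. Dienol ⇒ aryl aldehyde + C4 phosphonate. Diynoate ⇒ aryl iodide + butadiyne + chloroformate. The four oxygenated benzene rings are bought.

Assumption (stereochemistry): the SMILES has no stereodescriptor and no stereocentre, and the pigment occurs as a racemate, so no configuration has to be set; the only stereocentres on the way (in 12) are erased on aromatisation.
Assumption (biogenesis): the pathway is unproven, so the working hypothesis is the C6–C5 + C6–C5 cycloaromatisation, double phenol capture and dehydration outlined above.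

TBS = tert-butyldimethylsilyl. All five starting materials are catalogue items.

## Route

Step 1
Reactants: 1 4-(TBS-oxy)benzaldehyde; 2 triethyl 4-phosphonocrotonate
Product: 3 ethyl (2E,4E)-5-[4-(TBS-oxy)phenyl]penta-2,4-dienoate
Conditions: LiN(SiMe3)2 (1.1 equiv), THF, −78 °C to rt
Reagents that add atoms: none
Why: In this vinylogous Horner–Wadsworth–Emmons olefination the phosphonate-stabilised allyl anion adds reversibly to the non-enolisable aldehyde and eliminates to the conjugated (E)-alkene, while the existing (E)-enoate and the aryl silyl ether are untouched and no stereocentre is formed.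

Step 2
Reactants: 3 ethyl (2E,4E)-5-[4-(TBS-oxy)phenyl]penta-2,4-dienoate
Product: 4 (2E,4E)-5-[4-(TBS-oxy)phenyl]penta-2,4-dien-1-ol
Conditions: i-Bu2AlH (2.3 equiv), CH2Cl2, −78 °C; aq. potassium sodium tartrate
Reagents that add atoms: none
Why: This 1,2-reduction of a conjugated ester by an electrophilic aluminium hydride leaves the diene geometry and the aryl silyl ether intact at low temperature and creates no stereocentre.

Step 3
Reactants: 5 1,4-bis(trimethylsilyl)buta-1,3-diyne; 6 tert-butyl(4-iodophenoxy)dimethylsilane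
Product: 9 tert-butyldimethyl{4-[4-(trimethylsilyl)buta-1,3-diyn-1-yl]phenoxy}silane, via lithium silylbutadiynide 7 (not isolated), via chlorozinc silylbutadiynide 8 (not isolated)
Conditions: 5, MeLi·LiBr (1.0 equiv), THF, 0 °C to rt, 3 h; ZnCl2 (1.1 equiv), 0 °C; 6 (0.9 equiv), Pd(PPh3)4 (3 mol %), rt to 45 °C
Reagents that add atoms: none
Why: Methyllithium cleaves one unhindered C–SiMe3 bond because the diynyl anion is a good leaving group, transmetalation to zinc tames that anion, and Negishi alkynylation of the aryl iodide on zerovalent palladium gives the unsymmetrical diyne without homocoupling.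

Step 4
Reactants: 9 tert-butyldimethyl{4-[4-(trimethylsilyl)buta-1,3-diyn-1-yl]phenoxy}silane
Product: 11 methyl 5-[4-(TBS-oxy)phenyl]penta-2,4-diynoate, via lithium aryldiynide 10 (not isolated)
Conditions: MeLi·LiBr (1.05 equiv), THF, −78 to 0 °C; ClCO2Me (1.5 equiv), −78 to 0 °C
Reagents that add atoms: methyl chloroformate COC(=O)Cl
Why: The alkynyl SiMe3 group is attacked orders of magnitude faster than the tert-butyl-shielded aryl silyl ether, and C-acylation of the lithium diynide by the chloroformate (nucleophilic acyl substitution) installs the acid-level carbon.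

Step 5 (key step, ring B)
Reactants: 4 (2E,4E)-5-[4-(TBS-oxy)phenyl]penta-2,4-dien-1-ol; 11 methyl 5-[4-(TBS-oxy)phenyl]penta-2,4-diynoate
Product: 13 methyl 4'-(TBS-oxy)-4-(hydroxymethyl)-3-{[4-(TBS-oxy)phenyl]ethynyl}biphenyl-2-carboxylate, via cis-cyclohexa-1,4-diene adduct 12 (not isolated)
Conditions: 4 (1.0 equiv), 11 (1.2 equiv), BHT (5 mol %), 1,4-dioxane (1 M), 120 °C, sealed tube, 36 h; then DDQ (1.15 equiv), rt, 1 h
Reagents that add atoms: none
Why: In this intermolecular normal-electron-demand Diels–Alder reaction followed by DDQ dehydrogenation, the largest HOMO coefficient of the electron-rich 1-aryl diene (at the CH2OH-bearing terminus) meets the largest LUMO coefficient of the ester-activated triple bond (at its β-carbon), so the "ortho" adduct with aryl next to ester and CH2OH next to the spectator alkyne is favoured, dioxane suppresses the OH···O=C pre-association that would favour the other orientation, and the two cis stereocentres of racemic 12 set by suprafacial addition to the (E,E)-diene are erased on hydride abstraction and proton loss.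

Step 6
Reactants: 13 methyl 4'-(TBS-oxy)-4-(hydroxymethyl)-3-{[4-(TBS-oxy)phenyl]ethynyl}biphenyl-2-carboxylate; 14 (4-bromophenoxy)(tert-butyl)dimethylsilane
Product: 19 selaginellin, via aryllithium 15 (not isolated), via diaryl ketone 16 (not isolated), via tetrasilyl carbinol 17 (not isolated), via desilylated carbinol 18 (not isolated)
Conditions: 14 (4.5 equiv), n-BuLi (4.4 equiv), THF, −78 °C; 13, −78 to 0 °C; AcOH (12 equiv), then n-Bu4NF (12 equiv), 0 °C to rt; aqueous work-up at pH 4
Reagents that add atoms: none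
Why: Bromine–lithium exchange gives 15, of which one equivalent deprotonates the CH2OH and two undergo double 1,2-addition to a biaryl-2-carboxylate whose second ortho group is only a slim alkyne, then acetic-acid-buffered fluoride removes the four aryl silyl ethers without forming phenoxides that n-BuBr could alkylate, and the p-hydroxytrityl alcohol 18 loses water through its bis(4-hydroxyphenyl)carbenium ion (E1-type dehydrative dearomatisation) to give the p-quinone methide with no stereocentre formed.

## Compound list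
1 | 4-(TBS-oxy)benzaldehyde | O=Cc1ccc(O[Si](C)(C)C(C)(C)C)cc1 | starting material
2 | triethyl 4-phosphonocrotonate = ethyl (E)-4-(diethoxyphosphoryl)but-2-enoate | CCOC(=O)/C=C/CP(=O)(OCC)OCC | starting material
3 | ethyl (2E,4E)-5-[4-(TBS-oxy)phenyl]penta-2,4-dienoate | CCOC(=O)/C=C/C=C/c1ccc(O[Si](C)(C)C(C)(C)C)cc1 | intermediate
4 | (2E,4E)-5-[4-(TBS-oxy)phenyl]penta-2,4-dien-1-ol | OC/C=C/C=C/c1ccc(O[Si](C)(C)C(C)(C)C)cc1 | intermediate
5 | 1,4-bis(trimethylsilyl)buta-1,3-diyne | C[Si](C)(C)C#CC#C[Si](C)(C)C | starting material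
6 | tert-butyl(4-iodophenoxy)dimethylsilane | Ic1ccc(O[Si](C)(C)C(C)(C)C)cc1 | starting material
7 | lithium 4-(trimethylsilyl)buta-1,3-diyn-1-ide | [Li]C#CC#C[Si](C)(C)C | intermediate
8 | chloro[4-(trimethylsilyl)buta-1,3-diyn-1-yl]zinc | Cl[Zn]C#CC#C[Si](C)(C)C | intermediate
9 | tert-butyldimethyl{4-[4-(trimethylsilyl)buta-1,3-diyn-1-yl]phenoxy}silane | C[Si](C)(C)C#CC#Cc1ccc(O[Si](C)(C)C(C)(C)C)cc1 | intermediate
10 | lithium 4-[4-(TBS-oxy)phenyl]buta-1,3-diyn-1-ide | [Li]C#CC#Cc1ccc(O[Si](C)(C)C(C)(C)C)cc1 | intermediate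
11 | methyl 5-[4-(TBS-oxy)phenyl]penta-2,4-diynoate | COC(=O)C#CC#Cc1ccc(O[Si](C)(C)C(C)(C)C)cc1 | intermediate
12 | methyl cis-6-[4-(TBS-oxy)phenyl]-3-(hydroxymethyl)-2-{[4-(TBS-oxy)phenyl]ethynyl}cyclohexa-1,4-diene-1-carboxylate (racemic, one enantiomer drawn) | COC(=O)C1=C(C#Cc2ccc(O[Si](C)(C)C(C)(C)C)cc2)[C@@H](CO)C=C[C@H]1c1ccc(O[Si](C)(C)C(C)(C)C)cc1 | intermediate
13 | methyl 4'-(TBS-oxy)-4-(hydroxymethyl)-3-{[4-(TBS-oxy)phenyl]ethynyl}biphenyl-2-carboxylate | COC(=O)c1c(C#Cc2ccc(O[Si](C)(C)C(C)(C)C)cc2)c(CO)ccc1-c1ccc(O[Si](C)(C)C(C)(C)C)cc1 | intermediate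
14 | (4-bromophenoxy)(tert-butyl)dimethylsilane | Brc1ccc(O[Si](C)(C)C(C)(C)C)cc1 | starting material
15 | [4-(TBS-oxy)phenyl]lithium | [Li]c1ccc(O[Si](C)(C)C(C)(C)C)cc1 | intermediate
16 | [4'-(TBS-oxy)-4-(hydroxymethyl)-3-{[4-(TBS-oxy)phenyl]ethynyl}biphenyl-2-yl][4-(TBS-oxy)phenyl]methanone (lithium alkoxide in the flask, drawn neutral) | O=C(c1ccc(O[Si](C)(C)C(C)(C)C)cc1)c1c(C#Cc2ccc(O[Si](C)(C)C(C)(C)C)cc2)c(CO)ccc1-c1ccc(O[Si](C)(C)C(C)(C)C)cc1 | intermediate
17 | [4'-(TBS-oxy)-4-(hydroxymethyl)-3-{[4-(TBS-oxy)phenyl]ethynyl}biphenyl-2-yl]bis[4-(TBS-oxy)phenyl]methanol (drawn neutral) | OC(c1ccc(O[Si](C)(C)C(C)(C)C)cc1)(c1ccc(O[Si](C)(C)C(C)(C)C)cc1)c1c(C#Cc2ccc(O[Si](C)(C)C(C)(C)C)cc2)c(CO)ccc1-c1ccc(O[Si](C)(C)C(C)(C)C)cc1 | intermediate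
18 | [4'-hydroxy-4-(hydroxymethyl)-3-[(4-hydroxyphenyl)ethynyl]biphenyl-2-yl]bis(4-hydroxyphenyl)methanol | OC(c1ccc(O)cc1)(c1ccc(O)cc1)c1c(C#Cc2ccc(O)cc2)c(CO)ccc1-c1ccc(O)cc1 | intermediate
19 | selaginellin | O=C1C=CC(=C(c2ccc(O)cc2)c2c(-c3ccc(O)cc3)ccc(CO)c2C#Cc2ccc(O)cc2)C=C1 | target

## Step count and risks
Total steps: 6. Longest linear sequence: 4 (3 → 4 → 5 → 6, or 1 → 2 → 5 → 6).

**Step 5.** The β-alkynyl ynoate may react too slowly, the regioselectivity may be only moderate, or 11 may oligomerise on heating.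
- The fallback replaces the thermal cycloaddition and oxidation by a redox-neutral, palladium-templated enyne–diyne cross-benzannulation. It sets out from 1 and comes back at 13.
- Takai olefination of 1 (CHI3, CrCl2, THF, 0 °C) gives tert-butyl{4-[(E)-2-iodoethenyl]phenoxy}dimethylsilane F1.
- Sonogashira coupling of F1 with propargyl alcohol (PdCl2(PPh3)2, CuI, Et3N, rt) gives (E)-5-[4-(TBS-oxy)phenyl]pent-4-en-2-yn-1-ol F2.
- F2 is heated with 11 and Pd(PPh3)4 (5 mol %) in toluene at 80–100 °C. The alkyne terminus of F2 bonds to the alkynyl-bearing carbon of the ester-activated triple bond of 11, which is the regiochemical rule of this benzannulation. After the hydrogen shift this gives 13 directly, with no oxidant.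

**Step 6.** The addition may stall at the hindered ester or at ketone 16, and the one-flask unmasking may be messy.
- The fallback forms one aryl–carbon bond before ring B is made, so only one addition to an isolated ketone remains. It sets out from 9 and comes back at 16.
- Diynide 10, made from 9 as in step 4, is added to aldehyde 1 to give racemic 1,5-bis[4-(TBS-oxy)phenyl]penta-2,4-diyn-1-ol F3.
- MnO2 in CH2Cl2 oxidises F3 to 1,5-bis[4-(TBS-oxy)phenyl]penta-2,4-diyn-1-one F4, which is a stronger dienophile than 11.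
- Cycloaddition of F4 with 4 passes through the cis-cyclohexadienyl ketone F5, and DDQ then delivers 16 as an isolated compound.
- 16 takes up 15 once to give 17. Carbinol 17 is purified and unmasked with buffered n-Bu4NF in a separate operation.

**Step 4.** MeLi may erode the aryl silyl ether, or the diynide and diynoate may decompose.
- The fallback reverses the order of bond formation, so the aryl silyl ether never meets MeLi. It sets out from 5 and comes back at 11.
- Diynide 7, made from 5 as in step 3, is trapped with ClCO2Me to give methyl 5-(trimethylsilyl)penta-2,4-diynoate F6.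
- F6 is coupled with 6 by silicon-to-copper transmetalation and palladium catalysis (CuCl 1.1 equiv, Pd(PPh3)4 5 mol %, DMF, 60 °C) to give 11. This bypasses 9.

## Further compounds
F1 | step 5 | tert-butyl{4-[(E)-2-iodoethenyl]phenoxy}dimethylsilane | I/C=C/c1ccc(O[Si](C)(C)C(C)(C)C)cc1
F2 | step 5 | (E)-5-[4-(TBS-oxy)phenyl]pent-4-en-2-yn-1-ol | OCC#C/C=C/c1ccc(O[Si](C)(C)C(C)(C)C)cc1
F3 | step 6 | 1,5-bis[4-(TBS-oxy)phenyl]penta-2,4-diyn-1-ol (racemic) | OC(C#CC#Cc1ccc(O[Si](C)(C)C(C)(C)C)cc1)c1ccc(O[Si](C)(C)C(C)(C)C)cc1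
F4 | step 6 | 1,5-bis[4-(TBS-oxy)phenyl]penta-2,4-diyn-1-one | O=C(C#CC#Cc1ccc(O[Si](C)(C)C(C)(C)C)cc1)c1ccc(O[Si](C)(C)C(C)(C)C)cc1
F5 | step 6 | cis-{6-[4-(TBS-oxy)phenyl]-3-(hydroxymethyl)-2-{[4-(TBS-oxy)phenyl]ethynyl}cyclohexa-1,4-dien-1-yl}[4-(TBS-oxy)phenyl]methanone (racemic, one enantiomer drawn) | O=C(c1ccc(O[Si](C)(C)C(C)(C)C)cc1)C1=C(C#Cc2ccc(O[Si](C)(C)C(C)(C)C)cc2)[C@@H](CO)C=C[C@H]1c1ccc(O[Si](C)(C)C(C)(C)C)cc1
F6 | step 4 | methyl 5-(trimethylsilyl)penta-2,4-diynoate | COC(=O)C#CC#C[Si](C)(C)C
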